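The runs are calculated with made-up constants; scatter was added.

- Take one point, a hundredth of the L charged, as the unit: in this flask it is 0.200 mM of [L].

all flasks: L 20 mM
- cedar: D 6 mM; Q 2 µM; temperature 5 °C; the very flask that is asked about, followed so far
- ash: D 6 mM; Q 2 µM; temperature −10 °C; run made earlier
- flask: D 6.00 mM; Q 2.0 µM; temperature 5 °C; time 4.0 d

| run | time / d | Z / % |
|---|---|---|
| cedar | 0.500 | 18.3 |
| cedar | 0.833 | 23.5 |
| cedar | 1.25 | 26.5 |
| cedar | 1.67 | 28.0 |
| cedar | 2.50 | 28.9 |
| cedar | 3.00 | 27.0 |
| ash | 1.04 | 16.6 |
| ash | 1.67 | 23.5 |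
| ash | 2.50 | 28.1 |
| ash | 4.00 | 31.6 |
| ash | 5.00 | 32.7 |
| ash | 6.00 | 33.1 |

(standard deviation of a reading: 0.5 percentage points)

- Z taken out counts as made
- additions bring no volume worth counting

- Saturday's: change nothing and wait 8.0 d more
- Monday's: at 4.0 d raise the temperature by 10 K, then wait 8.0 d
- Friday's: at 4.0 d add Q, 100% of the amount charged, then wait 8.0 d
- Wednesday's: at 4.0 d take out 90% of the Z then present, then wait 8.0 d

* Z, in percent of the L first charged, at 4.0 d
* what to do for the largest gain in Z; "none" if nothing gains more than 2 percentage points (Saturday's / Monday's / Friday's / Wednesday's / none)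
* Z present, with what was taken out counted in, in percent of the L first charged, after Monday's
* Z present, with what was taken out counted in, in percent of the L first charged, after Wednesday's

- Read the stall first: in cedar, the flask asked about, [Z] lies flat from 1.67 d on, and the readings from there average 28.0%. Commit to that for "now".
- Follow one Q molecule: divide the stall [Z] read in cedar by the [Q] charged there to get 2800 turns per Q, the turnover number. So Q is a catalyst, and at each turn it makes a Z or stops, with a chance of 0.0357% of stopping. Colder ash reads 3310 turns, more than cedar.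
- Bound Wednesday's total from below: if Q has stopped, nothing re-forms, and the total stays at 28.0%.
- Bound it from above: if the stall is a balance, the flask could rebuild the stall whole, giving 53.1%. Tighten this, since the same share forms from a smaller pool of L and Z, to 46.1%.
- Commit to the lower bound, as my own judgement. Then Monday's and Wednesday's stay at 28.0%, and Friday's new Q can add up to 28.0% more, so name Friday's as best.
- Place the forecast: now 27.5%, best Wednesday's, Monday's 23%, and Wednesday's 44%, which stands inside the bracket near its top, on the ground “Removing Z lets it re-form”.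
- Read the flask: now 27.8%, best Friday's, which gains 8 percentage points, Monday's 27.8%, Wednesday's 27.8%, within 0.5 points of the bottom of the bracket.

    L + Q → Z + Q, rate k1*[L]^1.5*[Q]/(1 + ([L]/Kh1)^1.5) (15.0 mM, k = 1.90 × 10⁵ /M^1.5/h, Ea = 38.0 kJ/mol)
    Q + Z → E (k = 18.0 /M/h, Ea = 54.0 kJ/mol)
    L + D → G (k = 5.80 /M/h, Ea = 45.0 kJ/mol)
    Q → X (k = 0.00140 /h, Ea = 285 kJ/mol)
    (constants at 5 °C)

- Count turns per Q again: the flask gives 2780, and a neighbour flask, charged with 1.20 µM of Q, reaches 21.8% of the L charged as Z, or 3640 turns, more than the 2800 read from cedar.
- Compare the two ends of Q in the flask: with [Z] at the stall, the half-life of Q against Z is 0.288 d, far shorter than the 21 d of Q to X, as that step stood at 0.293 d. At 4.00 d the catalyst stands 97.5% as E and 2.46% as X, with 0.0172% still able to turn over.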